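**Retrosynthetic overview**

- Ring C is closed last, by a catalyst-controlled oxa-Michael addition of the C8a hydroxyl onto an alkylidene β-keto ester (O1–C2). Before that, C3 is attached to the ring A ester by a crossed Claisen condensation (C3–C4) and C2 by Knoevenagel condensation with veratraldehyde (C2–C3). The C3 ester is then removed.
- The strategy rests on ring A (C4a, C5, C6, C7, C8, C8a). It carries oxygen on C7 and C8a, the acyl carbon C4 on C4a, prenyl groups on C6 and C8 and hydrogen on C5. This is the pattern of a folded linear 3,5,7-tricarbonyl heptanoate whose two inner methines are already prenylated.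
- Ring A is therefore built from an open chain: C4a–C5 aldol closure and aromatisation of methyl 7,7-dimethoxy-3,5-dioxo-4,6-diprenylheptanoate gives the 3,5-diprenyl-β-resorcylate, with no aromatic prenylation.
- The chain is cut between its C4 and C5 into the dianion of γ-prenylated methyl acetoacetate and the Weinreb amide of α-prenylated 3,3-dimethoxypropanoic acid. Both prenyl groups come from prenyl bromide by enolate alkylation.
- Order of ring formation: ring A (step 5), then ring C (step 9). Ring B is bought with veratraldehyde.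

Key step: step 5

Remark: the sense of induction of the cinchona thiourea in step 9 is checked in the first run. The pseudoenantiomer that furnishes the 2S ketone 18 is the one used.

**Step 1**
Reactants: 1 methyl acetoacetate; 2 prenyl bromide
Product: 3 methyl 7-methyl-3-oxooct-6-enoate
Conditions: NaH, THF, 0 °C; n-BuLi, 0 °C; then 2, 0 °C to rt; aq HCl
Reagents that add atoms: none
Why: γ-Alkylation of the acetoacetate dianion: the terminal carbanion formed last is the most nucleophilic site and should displace the allylic bromide by SN2 at the primary carbon.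

**Step 2**
Reactants: 4 methyl 3,3-dimethoxypropanoate; 2 prenyl bromide
Product: 5 methyl 2-(dimethoxymethyl)-5-methylhex-4-enoate (racemic)
Conditions: LiN(i-Pr)2, THF, −78 °C; then 2, DMPU, −78 to −30 °C; aq NH4Cl
Reagents that add atoms: none
Why: Ester enolate alkylation with an allylic bromide at low temperature, where loss of methoxide from the enolate should be slow; the new stereocentre is formed racemic and is erased when ring A aromatises.

**Step 3**
Reactants: 5 methyl 2-(dimethoxymethyl)-5-methylhex-4-enoate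
Product: 6 2-(dimethoxymethyl)-N-methoxy-N,5-dimethylhex-4-enamide (racemic)
Conditions: MeNHOMe·HCl, i-PrMgCl, THF, −20 to 0 °C; aq NH4Cl
Reagents that add atoms: N,O-dimethylhydroxylamine hydrochloride, CNOC.Cl
Why: Weinreb amide formation by aminolysis of the ester with the chloromagnesium amide, conditions that leave the acetal and the alkene untouched; the α-centre stays racemic.

**Step 4**
Reactants: 3 methyl 7-methyl-3-oxooct-6-enoate; 6 2-(dimethoxymethyl)-N-methoxy-N,5-dimethylhex-4-enamide
Product: 7 methyl 7,7-dimethoxy-4,6-bis(3-methylbut-2-en-1-yl)-3,5-dioxoheptanoate (mixture of diastereomers and enol forms)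
Conditions: 3 (2.2 equiv), NaH, THF, 0 °C; n-BuLi, 0 °C; then 6, −78 to 0 °C; aq NH4Cl
Reagents that add atoms: none
Why: Claisen-type C-acylation of the β-keto ester dianion at its γ-carbon by the Weinreb amide, whose chelated tetrahedral intermediate stops at the ketone stage; the two new stereocentres are uncontrolled and both vanish in step 5.

**Step 5**
Reactants: 7 methyl 7,7-dimethoxy-4,6-bis(3-methylbut-2-en-1-yl)-3,5-dioxoheptanoate
Product: 9 methyl 2,4-dihydroxy-3,5-bis(3-methylbut-2-en-1-yl)benzoate, via tetracarbonyl aldehyde 8 (not isolated)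
Conditions: (a) 1 M aq HCl, THF, 0 °C to rt; (b) crude 8, K2CO3, MeOH, rt; (c) 1 M aq HCl to pH 3
Reagents that add atoms: none
Why: Dilute acid hydrolyses the acetal of 7 to the C7 aldehyde 8 (any β-methoxy enone from loss of one methanol reacts on in the same sense), and in methanolic carbonate the enolate of the C2 methylene, the only CH2 of the chain and flanked by the ester and the C3 ketone, adds to C7; E1cB loss of water gives the C2=C7 alkene, and enolisation of the C3 and C5 ketones towards C4 and C6 completes the benzene ring. The closest known reaction type is the biomimetic aldol cyclisation and aromatisation of 3,5,7-tricarbonyl esters to β-resorcylates, here run with an aldehyde terminus and two alkylated methines. Ring A closes in a 6-(enolendo)-exo-trig mode (6-endo-trig addition–elimination where the methoxy enone is the electrophile). No stereocentre is formed, and the two uncontrolled centres of 7 are erased. The step needs carbon rather than oxygen closure and aldol rather than Claisen folding: in basic methanol the oxygen-closed pyranols reopen while the arene is an irreversible sink, the acid stage is kept cold and short so that dehydration to a 4-pyranone does not set in, and Claisen attack of C6 on the ester is slow because it would build a quaternary carbon from the most stabilised enolate. Because both prenyl groups sit on C4 and C6 of the chain before the ring exists, the 3,5-substitution of the resorcylate is fixed by the chain and not by aromatic substitution.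

**Step 6**
Reactants: 9 methyl 2,4-dihydroxy-3,5-bis(3-methylbut-2-en-1-yl)benzoate
Product: 10 methyl 4-[(tert-butyldimethylsilyl)oxy]-2-hydroxy-3,5-bis(3-methylbut-2-en-1-yl)benzoate
Conditions: TBSCl, imidazole, DMAP (cat.), DMF, rt to 40 °C
Reagents that add atoms: tert-butyldimethylsilyl chloride (TBSCl), CC(C)(C)[Si](C)(C)Cl
Why: Phenol silylation: the 2-hydroxyl is held in a hydrogen bond to the ester carbonyl and is much less nucleophilic, so the silyl chloride should take the free 4-hydroxyl despite its two ortho prenyl groups.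

**Step 7**
Reactants: 10 methyl 4-[(tert-butyldimethylsilyl)oxy]-2-hydroxy-3,5-bis(3-methylbut-2-en-1-yl)benzoate; 11 tert-butyl acetate
Product: 12 tert-butyl 3-{4-[(tert-butyldimethylsilyl)oxy]-2-hydroxy-3,5-bis(3-methylbut-2-en-1-yl)phenyl}-3-oxopropanoate
Conditions: 11 (4 equiv), LiN(i-Pr)2 (4.2 equiv), THF, −78 °C; then 10, −78 to 0 °C; aq NH4Cl
Reagents that add atoms: none
Why: Crossed Claisen condensation: excess lithium enolate of tert-butyl acetate first forms the phenoxide and then acylates at the methyl ester, and deprotonation of the β-keto ester product prevents a second addition.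

**Step 8**
Reactants: 12 tert-butyl 3-{4-[(tert-butyldimethylsilyl)oxy]-2-hydroxy-3,5-bis(3-methylbut-2-en-1-yl)phenyl}-3-oxopropanoate; 13 3,4-dimethoxybenzaldehyde
Product: 14 tert-butyl 2-{4-[(tert-butyldimethylsilyl)oxy]-2-hydroxy-3,5-bis(3-methylbut-2-en-1-yl)benzoyl}-3-(3,4-dimethoxyphenyl)prop-2-enoate
Conditions: piperidine (cat.), AcOH (cat.), 4 Å molecular sieves, toluene, rt
Reagents that add atoms: none
Why: Knoevenagel condensation of the active methylene with the aromatic aldehyde under piperidinium acetate, with sieves taking up the water; the hydrogen-bonded phenol should not add to the new alkene at room temperature without a stronger catalyst.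

**Step 9**
Reactants: 14 tert-butyl 2-{4-[(tert-butyldimethylsilyl)oxy]-2-hydroxy-3,5-bis(3-methylbut-2-en-1-yl)benzoyl}-3-(3,4-dimethoxyphenyl)prop-2-enoate
Product: 18 (2S)-7-[(tert-butyldimethylsilyl)oxy]-2-(3,4-dimethoxyphenyl)-6,8-bis(3-methylbut-2-en-1-yl)-2,3-dihydro-4H-chromen-4-one, via cyclised tert-butyl ester 15 (not isolated), via bis-trimethylsilyl derivative 16 (not isolated), via beta-keto acid 17 (not isolated)
Conditions: thiourea from 9-amino-9-deoxy-epi-quinidine or 9-amino-9-deoxy-epi-quinine and 3,5-bis(trifluoromethyl)phenyl isothiocyanate (10 mol%, whichever pseudoenantiomer delivers (2S)-18), toluene, −25 °C; then 2,6-lutidine, TMSOTf, CH2Cl2, −25 to 0 °C; pH 5 phosphate buffer; toluene, 60 °C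
Reagents that add atoms: none
Why: Intramolecular oxa-Michael addition (6-endo-trig) under bifunctional cinchona thiourea catalysis, in which the thiourea binds the two carbonyls of the alkylidene β-keto ester and the quinuclidine nitrogen delivers the phenol to one face of the benzylic carbon, which sets C2; silyl triflate cleavage of the tert-butyl ester and decarboxylation of the β-keto acid then remove the C3 ester without base, so that C2 should not open back to the chalcone.

**Step 10**
Reactants: 18 (2S)-7-[(tert-butyldimethylsilyl)oxy]-2-(3,4-dimethoxyphenyl)-6,8-bis(3-methylbut-2-en-1-yl)-2,3-dihydro-4H-chromen-4-one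
Product: 19 (2S)-2-(3,4-dimethoxyphenyl)-7-hydroxy-6,8-bis(3-methylbut-2-en-1-yl)-2,3-dihydro-4H-chromen-4-one
Conditions: HF·pyridine, pyridine, THF, 0 °C to rt
Reagents that add atoms: none
Why: Fluoride cleavage of the aryl silyl ether under pyridine-buffered HF, which avoids the base-induced ring opening that would racemise C2 and is mild enough to leave the prenyl alkenes alone.

**Compound list**

1 | methyl acetoacetate | COC(=O)CC(C)=O | starting material
2 | prenyl bromide (1-bromo-3-methylbut-2-ene) | CC(C)=CCBr | starting material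
3 | methyl 7-methyl-3-oxooct-6-enoate | COC(=O)CC(=O)CCC=C(C)C | intermediate
4 | methyl 3,3-dimethoxypropanoate | COC(=O)CC(OC)OC | starting material
5 | methyl 2-(dimethoxymethyl)-5-methylhex-4-enoate (racemic) | COC(=O)C(CC=C(C)C)C(OC)OC | intermediate
6 | 2-(dimethoxymethyl)-N-methoxy-N,5-dimethylhex-4-enamide (racemic) | CON(C)C(=O)C(CC=C(C)C)C(OC)OC | intermediate
7 | methyl 7,7-dimethoxy-4,6-bis(3-methylbut-2-en-1-yl)-3,5-dioxoheptanoate (diastereomer and enol mixture) | COC(=O)CC(=O)C(CC=C(C)C)C(=O)C(CC=C(C)C)C(OC)OC | intermediate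
8 | methyl 4,6-bis(3-methylbut-2-en-1-yl)-3,5,7-trioxoheptanoate (tautomer mixture) | COC(=O)CC(=O)C(CC=C(C)C)C(=O)C(CC=C(C)C)C=O | intermediate (not isolated)
9 | methyl 2,4-dihydroxy-3,5-bis(3-methylbut-2-en-1-yl)benzoate | COC(=O)c1cc(CC=C(C)C)c(O)c(CC=C(C)C)c1O | intermediate
10 | methyl 4-[(tert-butyldimethylsilyl)oxy]-2-hydroxy-3,5-bis(3-methylbut-2-en-1-yl)benzoate | COC(=O)c1cc(CC=C(C)C)c(O[Si](C)(C)C(C)(C)C)c(CC=C(C)C)c1O | intermediate
11 | tert-butyl acetate | CC(=O)OC(C)(C)C | starting material
12 | tert-butyl 3-{4-[(tert-butyldimethylsilyl)oxy]-2-hydroxy-3,5-bis(3-methylbut-2-en-1-yl)phenyl}-3-oxopropanoate | CC(C)(C)OC(=O)CC(=O)c1cc(CC=C(C)C)c(O[Si](C)(C)C(C)(C)C)c(CC=C(C)C)c1O | intermediate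
13 | 3,4-dimethoxybenzaldehyde (veratraldehyde) | COc1ccc(C=O)cc1OC | starting material
14 | tert-butyl 2-{4-[(tert-butyldimethylsilyl)oxy]-2-hydroxy-3,5-bis(3-methylbut-2-en-1-yl)benzoyl}-3-(3,4-dimethoxyphenyl)prop-2-enoate (alkene geometry not fixed) | COc1ccc(C=C(C(=O)OC(C)(C)C)C(=O)c2cc(CC=C(C)C)c(O[Si](C)(C)C(C)(C)C)c(CC=C(C)C)c2O)cc1OC | intermediate
15 | tert-butyl (2R)-7-[(tert-butyldimethylsilyl)oxy]-2-(3,4-dimethoxyphenyl)-4-hydroxy-6,8-bis(3-methylbut-2-en-1-yl)-2H-chromene-3-carboxylate (enol form of the 4-oxochromane-3-carboxylate; same spatial arrangement at C2 as the target, descriptor R by priority change only) | COc1ccc([C@@H]2C(C(=O)OC(C)(C)C)=C(O)c3cc(CC=C(C)C)c(O[Si](C)(C)C(C)(C)C)c(CC=C(C)C)c3O2)cc1OC | intermediate (not isolated)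
16 | trimethylsilyl (2R)-7-[(tert-butyldimethylsilyl)oxy]-2-(3,4-dimethoxyphenyl)-6,8-bis(3-methylbut-2-en-1-yl)-4-[(trimethylsilyl)oxy]-2H-chromene-3-carboxylate | COc1ccc([C@@H]2C(C(=O)O[Si](C)(C)C)=C(O[Si](C)(C)C)c3cc(CC=C(C)C)c(O[Si](C)(C)C(C)(C)C)c(CC=C(C)C)c3O2)cc1OC | intermediate (not isolated)
17 | (2R)-7-[(tert-butyldimethylsilyl)oxy]-2-(3,4-dimethoxyphenyl)-4-hydroxy-6,8-bis(3-methylbut-2-en-1-yl)-2H-chromene-3-carboxylic acid (enol form of the β-keto acid) | COc1ccc([C@@H]2C(C(=O)O)=C(O)c3cc(CC=C(C)C)c(O[Si](C)(C)C(C)(C)C)c(CC=C(C)C)c3O2)cc1OC | intermediate (not isolated)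
18 | (2S)-7-[(tert-butyldimethylsilyl)oxy]-2-(3,4-dimethoxyphenyl)-6,8-bis(3-methylbut-2-en-1-yl)-2,3-dihydro-4H-chromen-4-one | COc1ccc([C@@H]2CC(=O)c3cc(CC=C(C)C)c(O[Si](C)(C)C(C)(C)C)c(CC=C(C)C)c3O2)cc1OC | intermediate
19 | (2S)-2-(3,4-dimethoxyphenyl)-7-hydroxy-6,8-bis(3-methylbut-2-en-1-yl)-2,3-dihydro-4H-chromen-4-one (IN0946) | COc1ccc([C@@H]2CC(=O)c3cc(CC=C(C)C)c(O)c(CC=C(C)C)c3O2)cc1OC | target

**Step count and risks**

Total step count: 10. Longest linear sequence: 9 steps (steps 2, 3, 4, 5, 6, 7, 8, 9 and 10, from 4).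

Steps most likely to fail:

1. Step 5. The chain may close through oxygen and dehydrate to a 4-pyranone during the acid stage, or be cut by retro-Claisen cleavage in the basic stage, before the C2 enolate reaches C7. Fallback: ring A is not built from the chain but prenylated by cross-coupling. This sets out from prenyl bromide 2 and comes back at 9.
   - Purchased methyl 2,4-dihydroxybenzoate F1 is iodinated at C3 and C5 (benzyltrimethylammonium dichloroiodate, NaHCO3, CH2Cl2–MeOH) to methyl 2,4-dihydroxy-3,5-diiodobenzoate F2.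
   - F2 is acetylated (Ac2O, pyridine) to methyl 2,4-diacetoxy-3,5-diiodobenzoate F3.
   - 2 is converted with Bu3SnLi (from Bu3SnH and LiN(i-Pr)2, THF, −78 °C) into tributyl(3-methylbut-2-en-1-yl)stannane F4.
   - Double Stille coupling of F3 with F4 (Pd(PPh3)4, a zerovalent palladium complex, DMF, 90 °C) should give methyl 2,4-diacetoxy-3,5-bis(3-methylbut-2-en-1-yl)benzoate F5.
   - K2CO3 in MeOH removes both acetates to give 9.

2. Step 4. The secondary carbanion of the dianion may act only as a base towards the α-branched amide, so that enolisation replaces acylation. Fallback: the bond is made by aldol addition and the ketone is restored by oxidation. This sets out from 6 and comes back at 7.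
   - Reduction of 6 with i-Bu2AlH (THF, −78 °C) gives 2-(dimethoxymethyl)-5-methylhex-4-enal F6.
   - The dianion of 3 (NaH, n-BuLi, THF) adds to F6 at −78 °C to give methyl 5-hydroxy-7,7-dimethoxy-4,6-bis(3-methylbut-2-en-1-yl)-3-oxoheptanoate F7 as a diastereomer mixture.
   - Dess–Martin periodinane with NaHCO3 in CH2Cl2 oxidises the C5 alcohol to give 7.

3. Step 9. Facial selectivity may be poor on this crowded phenol, or the C2 centre may erode by retro-oxa-Michael opening before the ester is removed. Fallback: the stereocentre is set by carbon–carbon bond formation on a chromone. This sets out from 12 and comes back at 18.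
   - 12 is freed of its tert-butyl ester and decarboxylated (TMSOTf, 2,6-lutidine, CH2Cl2; buffer; 60 °C) to 1-{4-[(tert-butyldimethylsilyl)oxy]-2-hydroxy-3,5-bis(3-methylbut-2-en-1-yl)phenyl}ethan-1-one F8.
   - N,N-Dimethylformamide dimethyl acetal in toluene at 90 °C gives the enaminone (E)-3-(dimethylamino)-1-{4-[(tert-butyldimethylsilyl)oxy]-2-hydroxy-3,5-bis(3-methylbut-2-en-1-yl)phenyl}prop-2-en-1-one F9.
   - Dilute HCl in CH2Cl2 at rt closes F9, with loss of dimethylamine, to 7-[(tert-butyldimethylsilyl)oxy]-6,8-bis(3-methylbut-2-en-1-yl)-4H-chromen-4-one F10.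
   - Asymmetric conjugate addition of 3,4-dimethoxyphenylboronic acid to F10 (Pd(OCOCF3)2, t-BuPyOx of the hand that gives the 2S product, NH4PF6, H2O, ClCH2CH2Cl, 60 °C) gives 18.

**Further compounds**

F1 | step 5 | methyl 2,4-dihydroxybenzoate | COC(=O)c1ccc(O)cc1O
F2 | step 5 | methyl 2,4-dihydroxy-3,5-diiodobenzoate | COC(=O)c1cc(I)c(O)c(I)c1O
F3 | step 5 | methyl 2,4-diacetoxy-3,5-diiodobenzoate | COC(=O)c1cc(I)c(OC(C)=O)c(I)c1OC(C)=O
F4 | step 5 | tributyl(3-methylbut-2-en-1-yl)stannane | CCCC[Sn](CCCC)(CCCC)CC=C(C)C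
F5 | step 5 | methyl 2,4-diacetoxy-3,5-bis(3-methylbut-2-en-1-yl)benzoate | COC(=O)c1cc(CC=C(C)C)c(OC(C)=O)c(CC=C(C)C)c1OC(C)=O
F6 | step 4 | 2-(dimethoxymethyl)-5-methylhex-4-enal | O=CC(CC=C(C)C)C(OC)OC
F7 | step 4 | methyl 5-hydroxy-7,7-dimethoxy-4,6-bis(3-methylbut-2-en-1-yl)-3-oxoheptanoate | COC(=O)CC(=O)C(CC=C(C)C)C(O)C(CC=C(C)C)C(OC)OC
F8 | step 9 | 1-{4-[(tert-butyldimethylsilyl)oxy]-2-hydroxy-3,5-bis(3-methylbut-2-en-1-yl)phenyl}ethan-1-one | CC(=O)c1cc(CC=C(C)C)c(O[Si](C)(C)C(C)(C)C)c(CC=C(C)C)c1O
F9 | step 9 | (E)-3-(dimethylamino)-1-{4-[(tert-butyldimethylsilyl)oxy]-2-hydroxy-3,5-bis(3-methylbut-2-en-1-yl)phenyl}prop-2-en-1-one | CN(C)/C=C/C(=O)c1cc(CC=C(C)C)c(O[Si](C)(C)C(C)(C)C)c(CC=C(C)C)c1O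
F10 | step 9 | 7-[(tert-butyldimethylsilyl)oxy]-6,8-bis(3-methylbut-2-en-1-yl)-4H-chromen-4-one | O=c1ccoc2c(CC=C(C)C)c(O[Si](C)(C)C(C)(C)C)c(CC=C(C)C)cc12
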